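**Retrosynthetic overview**
- The sulfate goes on last, onto the inner phenol only; the outer phenol (allyl) and the benzylic alcohol (silyl) are unmasked in the final pot under non-acidic conditions.
- C9–C11 bond: palladium-catalysed Negishi coupling of a cis-decalin C9 enol triflate with an ortho-silyloxy benzylic zinc chloride.
- Decalin: ring B is bought as 2-methylcyclohex-2-enone; the C4–C5 bond and the C5 stereocentre come from a nickel-catalysed enantioselective reductive conjugate addition of a tertiary bromide.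
- Ring A is then closed by intramolecular enolate alkylation (cis-fused, sets C10); the C8 methyl is added by enolate alkylation before triflation.
- Aryl part from catechol: mono-allyl ether, ortho-formylation (C11), para-chloromethylation (CH2OH carbon). Ring A is the only ring formed in the route.

Assumption: the SMILES is taken literally, i.e. a cis-fused decalin, (4aR,8aS) = 5R,10S in drimane numbering (used below; C11 is the benzylic CH2); the aryl sulfate is drawn as the free acid and is best stored as its sodium salt.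

**Decalin fragment**

Step 1
Reactants: 1 5-chloropentan-2-one
Product: 2 5-chloro-2-methylpentan-2-ol
Conditions: MeMgBr (1.1 equiv), Et2O, −30 → 0 °C; cold aq. NH4Cl quench
Reagents that add atoms: methylmagnesium bromide, C[Mg]Br
Why: Grignard 1,2-addition to the methyl ketone is fast at low temperature and the cold quench prevents the chloro alkoxide from closing to the tetrahydrofuran.

Step 2
Reactants: 2 5-chloro-2-methylpentan-2-ol
Product: 3 2-bromo-5-chloro-2-methylpentane
Conditions: 48% aq. HBr, 0 °C → rt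
Reagents that add atoms: hydrogen bromide, Br
Why: SN1 substitution through the tertiary cation converts only the tertiary alcohol, while the primary chloride is inert.

Step 3
Reactants: 3 2-bromo-5-chloro-2-methylpentane; 4 2-methylcyclohex-2-en-1-one
Product: 6 (3S)-3-(5-chloro-2-methylpentan-2-yl)-2-methylcyclohexan-1-one, via triethylsilyl enol ether 5 (not isolated)
Conditions: NiBr2·diglyme (10 mol %), iPr-BiOX (12 mol %, the enantiomer that gives the (3S)-ketone), Mn powder (2 equiv), Et3SiCl (1.5 equiv), DMA, 0 °C → rt; then 1 M HCl, THF, rt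
Reagents that add atoms: none
Why: Proposed new method: zerovalent nickel carrying the chiral bioxazoline adds to the enone with Et3SiCl to give a cyclic 1-silyloxyallyl complex of divalent nickel, the tertiary radical released from 3 by bromine abstraction is captured at the metal, and reductive elimination from trivalent nickel at the unsubstituted allyl terminus forms the C4–C5 bond on the metal-bound face, so the ligand (antipode fixed by screening) selects the enone face and sets C5 as (S) while the primary chloride stays untouched; the closest known reaction type is the racemic nickel-catalysed reductive conjugate addition of alkyl halides (tertiary ones included) to enones with silyl chloride trapping, together with bioxazoline-controlled enantioselective nickel reductive cross-couplings.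

Step 4
Reactants: 6 (3S)-3-(5-chloro-2-methylpentan-2-yl)-2-methylcyclohexan-1-one
Product: 8 (4aR,8aS)-5,5,8a-trimethyl-3,4,4a,5,6,7,8,8a-octahydronaphthalen-1(2H)-one, via potassium enolate 7 (not isolated)
Conditions: KOtBu (1.3 equiv), t-BuOH/THF, 50 °C
Reagents that add atoms: none
Why: Intramolecular enolate alkylation (6-exo-tet annulation) is possible only from the more substituted enolate, and the four-carbon tether anchored at C5 can reach C10 only on its own face by axial attack, so ring A closes cis-fused and C10 (8aS) is set from C5.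

Step 5
Reactants: 8 (4aR,8aS)-5,5,8a-trimethyl-3,4,4a,5,6,7,8,8a-octahydronaphthalen-1(2H)-one
Product: 10 (4aR,8aS)-2,5,5,8a-tetramethyl-3,4,4a,5,6,7,8,8a-octahydronaphthalen-1(2H)-one, via lithium enolate 9 (not isolated)
Conditions: LiN(iPr)2 (1.1 equiv, commercial solution), THF, −78 °C; MeI (1.5 equiv), −78 → 0 °C
Reagents that add atoms: iodomethane, CI
Why: Enolate alkylation at C8, the only enolisable position, installs the methyl group, and the configuration of the new methine is irrelevant because it becomes sp2 in step 6.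

Step 6
Reactants: 10 (4aR,8aS)-2,5,5,8a-tetramethyl-3,4,4a,5,6,7,8,8a-octahydronaphthalen-1(2H)-one
Product: 12 (4aR,8aS)-2,5,5,8a-tetramethyl-3,4,4a,5,6,7,8,8a-octahydronaphthalen-1-yl trifluoromethanesulfonate, via potassium enolate 11 (not isolated)
Conditions: KN(SiMe3)2 (1.3 equiv), THF, −78 → 0 °C; PhNTf2 (1.2 equiv), 0 °C → rt
Reagents that add atoms: N-phenylbis(trifluoromethanesulfonimide), O=S(=O)(N(c1ccccc1)S(=O)(=O)C(F)(F)F)C(F)(F)F
Why: Enol triflate formation by removal of the single remaining α-hydrogen and O-sulfonylation fixes the tetrasubstituted C8=C9 double bond regiospecifically, as with 2,2,6-trimethylcyclohexanone.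

**Aryl fragment**

Step 7
Reactants: 13 catechol
Product: 14 2-(prop-2-en-1-yloxy)phenol
Conditions: allyl bromide (1.0 equiv), K2CO3 (1.0 equiv), acetone, reflux
Reagents that add atoms: allyl bromide, C=CCBr
Why: Williamson mono-O-alkylation of the symmetrical diol with one equivalent of halide gives the mono-ether, which is separated from the bis-ether by extraction into base.

Step 8
Reactants: 14 2-(prop-2-en-1-yloxy)phenol
Product: 16 2-hydroxy-3-(prop-2-en-1-yloxy)benzaldehyde, via ortho-hydroxymethyl phenol 15 (not isolated)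
Conditions: MgCl2 (2 equiv), Et3N (4 equiv), (CH2O)n (6 equiv), MeCN, reflux
Reagents that add atoms: formaldehyde (from paraformaldehyde), C=O
Why: Magnesium-mediated ortho-formylation (Casnati–Skattebøl) delivers formaldehyde to the only free ortho position of the phenoxide, and a second formaldehyde oxidises the benzylic alcohol by hydride transfer.

Step 9
Reactants: 16 2-hydroxy-3-(prop-2-en-1-yloxy)benzaldehyde
Product: 17 5-(chloromethyl)-2-hydroxy-3-(prop-2-en-1-yloxy)benzaldehyde
Conditions: (CH2O)n, conc. HCl, 30 °C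
Reagents that add atoms: formaldehyde (from paraformaldehyde), C=O; hydrogen chloride, Cl
Why: Blanc chloromethylation goes para to the free hydroxyl, the only strongly activated open position, and the aldehyde deactivates the ring enough to stop diarylmethane formation.

Step 10
Reactants: 17 5-(chloromethyl)-2-hydroxy-3-(prop-2-en-1-yloxy)benzaldehyde
Product: 18 2-hydroxy-5-(hydroxymethyl)-3-(prop-2-en-1-yloxy)benzaldehyde
Conditions: H2O/acetone 1:1 (dilute), NaHCO3 (1.1 equiv), 50 °C
Reagents that add atoms: water, O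
Why: Solvolysis of the para-hydroxybenzyl chloride (SN1 through the quinone methide) in buffered aqueous acetone gives the benzylic alcohol.

Step 11
Reactants: 18 2-hydroxy-5-(hydroxymethyl)-3-(prop-2-en-1-yloxy)benzaldehyde
Product: 19 2-[(tert-butyldimethylsilyl)oxy]-5-{[(tert-butyldimethylsilyl)oxy]methyl}-3-(prop-2-en-1-yloxy)benzaldehyde
Conditions: TBSCl (2.5 equiv), imidazole (5 equiv), DMF, rt → 40 °C
Reagents that add atoms: tert-butyldimethylsilyl chloride, CC(C)(C)[Si](C)(C)Cl
Why: Imidazole-promoted silylation protects both hydroxyls, giving an aryl silyl ether and an alkyl silyl ether that can later be cleaved separately.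

Step 12
Reactants: 19 2-[(tert-butyldimethylsilyl)oxy]-5-{[(tert-butyldimethylsilyl)oxy]methyl}-3-(prop-2-en-1-yloxy)benzaldehyde
Product: 20 {2-[(tert-butyldimethylsilyl)oxy]-5-{[(tert-butyldimethylsilyl)oxy]methyl}-3-(prop-2-en-1-yloxy)phenyl}methanol
Conditions: NaBH4 (0.5 equiv), THF/MeOH 5:1, −10 °C, 20 min; pH 7 buffer quench
Reagents that add atoms: none
Why: Borohydride reduction of the aldehyde is fast in the cold, and the short, buffered work-up avoids oxygen-to-oxygen silyl migration onto the new benzylic alcohol.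

Step 13
Reactants: 20 {2-[(tert-butyldimethylsilyl)oxy]-5-{[(tert-butyldimethylsilyl)oxy]methyl}-3-(prop-2-en-1-yloxy)phenyl}methanol
Product: 22 tert-butyl{2-(chloromethyl)-4-{[(tert-butyldimethylsilyl)oxy]methyl}-6-(prop-2-en-1-yloxy)phenoxy}dimethylsilane, via benzylic mesylate 21 (not isolated)
Conditions: MsCl (1.2 equiv), Et3N (1.5 equiv), CH2Cl2, 0 °C → rt
Reagents that add atoms: methanesulfonyl chloride, CS(=O)(=O)Cl
Why: Mesylation followed by SN2 displacement of the activated benzylic mesylate by the chloride formed in the flask gives the benzyl chloride under conditions that leave both silyl ethers intact.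

**Fragment coupling and endgame**

Step 14
Reactants: 22 tert-butyl{2-(chloromethyl)-4-{[(tert-butyldimethylsilyl)oxy]methyl}-6-(prop-2-en-1-yloxy)phenoxy}dimethylsilane; 12 (4aR,8aS)-2,5,5,8a-tetramethyl-3,4,4a,5,6,7,8,8a-octahydronaphthalen-1-yl trifluoromethanesulfonate
Product: 24 tert-butyl{2-{[(4aR,8aS)-2,5,5,8a-tetramethyl-3,4,4a,5,6,7,8,8a-octahydronaphthalen-1-yl]methyl}-4-{[(tert-butyldimethylsilyl)oxy]methyl}-6-(prop-2-en-1-yloxy)phenoxy}dimethylsilane, via benzylic zinc chloride 23 (not isolated)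
Conditions: Zn dust (1.5 equiv), LiCl (1.5 equiv), THF, 25 °C; then 12 (0.8 equiv), Pd(OAc)2 (3 mol %), SPhos (6 mol %), THF, 50 °C
Reagents that add atoms: none
Why: Negishi coupling: LiCl-assisted zinc insertion gives the benzylic zinc reagent, which transmetalates readily to the palladium species formed by oxidative addition of the hindered enol triflate, so the C9–C11 bond is made with the alkene position fixed and both stereocentres untouched.

Step 15
Reactants: 24 tert-butyl{2-{[(4aR,8aS)-2,5,5,8a-tetramethyl-3,4,4a,5,6,7,8,8a-octahydronaphthalen-1-yl]methyl}-4-{[(tert-butyldimethylsilyl)oxy]methyl}-6-(prop-2-en-1-yloxy)phenoxy}dimethylsilane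
Product: 25 2-{[(4aR,8aS)-2,5,5,8a-tetramethyl-3,4,4a,5,6,7,8,8a-octahydronaphthalen-1-yl]methyl}-4-{[(tert-butyldimethylsilyl)oxy]methyl}-6-(prop-2-en-1-yloxy)phenol
Conditions: Cs2CO3 (0.5 equiv), DMF/H2O 10:1, rt
Reagents that add atoms: none
Why: Base-mediated hydrolysis cleaves the aryl silyl ether selectively over the alkyl silyl ether because phenoxide is the better leaving group, and the basic medium avoids acid-catalysed chroman formation between the free phenol and the C8=C9 alkene.

Step 16
Reactants: 25 2-{[(4aR,8aS)-2,5,5,8a-tetramethyl-3,4,4a,5,6,7,8,8a-octahydronaphthalen-1-yl]methyl}-4-{[(tert-butyldimethylsilyl)oxy]methyl}-6-(prop-2-en-1-yloxy)phenol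
Product: 26 2-{[(4aR,8aS)-2,5,5,8a-tetramethyl-3,4,4a,5,6,7,8,8a-octahydronaphthalen-1-yl]methyl}-4-{[(tert-butyldimethylsilyl)oxy]methyl}-6-(prop-2-en-1-yloxy)phenyl hydrogen sulfate
Conditions: SO3·pyridine (4 equiv), pyridine, 40 °C; aq. NaHCO3 work-up (handled as sodium salt)
Reagents that add atoms: sulfur trioxide–pyridine complex, O=S(=O)=O.c1ccncc1
Why: O-sulfation with the sulfur trioxide–pyridine complex can occur only at the single free hydroxyl, and the buffered basic medium protects the alkene and the silyl ether.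

Step 17
Reactants: 26 2-{[(4aR,8aS)-2,5,5,8a-tetramethyl-3,4,4a,5,6,7,8,8a-octahydronaphthalen-1-yl]methyl}-4-{[(tert-butyldimethylsilyl)oxy]methyl}-6-(prop-2-en-1-yloxy)phenyl hydrogen sulfate
Product: 28 2-{[(4aR,8aS)-2,5,5,8a-tetramethyl-3,4,4a,5,6,7,8,8a-octahydronaphthalen-1-yl]methyl}-6-hydroxy-4-(hydroxymethyl)phenyl hydrogen sulfate, via deallylated silyl ether 27 (not isolated)
Conditions: Pd(PPh3)4 (5 mol %), K2CO3 (3 equiv), MeOH, rt; then NH4F (10 equiv), 50 °C; sodium salt converted to the free acid on cold Dowex 50W (H+ form)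
Reagents that add atoms: none
Why: Tsuji–Trost-type deallylation (zerovalent palladium, methoxide as allyl acceptor) frees the outer phenol and fluoride then removes the primary silyl ether, both under non-acidic conditions that the aryl sulfate and the tetrasubstituted alkene tolerate.

**Compound list**
1 | 5-chloropentan-2-one | CC(=O)CCCCl | starting material
2 | 5-chloro-2-methylpentan-2-ol | CC(C)(O)CCCCl | intermediate
3 | 2-bromo-5-chloro-2-methylpentane | CC(C)(Br)CCCCl | intermediate
4 | 2-methylcyclohex-2-en-1-one | CC1=CCCCC1=O | starting material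
5 | triethyl{[(3R)-3-(5-chloro-2-methylpentan-2-yl)-2-methylcyclohex-1-en-1-yl]oxy}silane (not isolated) | ClCCCC(C)(C)[C@H]1CCCC(O[Si](CC)(CC)CC)=C1C | intermediate
6 | (3S)-3-(5-chloro-2-methylpentan-2-yl)-2-methylcyclohexan-1-one (mixture of C2 epimers) | ClCCCC(C)(C)[C@H]1CCCC(=O)C1C | intermediate
7 | potassium (3R)-3-(5-chloro-2-methylpentan-2-yl)-2-methylcyclohex-1-en-1-olate (not isolated) | [K+].ClCCCC(C)(C)[C@H]1CCCC([O-])=C1C | intermediate
8 | (4aR,8aS)-5,5,8a-trimethyl-3,4,4a,5,6,7,8,8a-octahydronaphthalen-1(2H)-one (cis-fused) | O=C1[C@@]2(C)CCCC(C)(C)[C@H]2CCC1 | intermediate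
9 | lithium (4aR,8aS)-5,5,8a-trimethyl-3,4,4a,5,6,7,8,8a-octahydronaphthalen-1-olate (not isolated) | [Li+].C1=C([O-])[C@@]2(C)CCCC(C)(C)[C@H]2CC1 | intermediate
10 | (4aR,8aS)-2,5,5,8a-tetramethyl-3,4,4a,5,6,7,8,8a-octahydronaphthalen-1(2H)-one (mixture of C2 epimers) | CC1C(=O)[C@@]2(C)CCCC(C)(C)[C@H]2CC1 | intermediate
11 | potassium (4aR,8aS)-2,5,5,8a-tetramethyl-3,4,4a,5,6,7,8,8a-octahydronaphthalen-1-olate (not isolated) | [K+].CC1=C([O-])[C@@]2(C)CCCC(C)(C)[C@H]2CC1 | intermediate
12 | (4aR,8aS)-2,5,5,8a-tetramethyl-3,4,4a,5,6,7,8,8a-octahydronaphthalen-1-yl trifluoromethanesulfonate | CC1=C(OS(=O)(=O)C(F)(F)F)[C@@]2(C)CCCC(C)(C)[C@H]2CC1 | intermediate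
13 | catechol (benzene-1,2-diol) | Oc1ccccc1O | starting material
14 | 2-(prop-2-en-1-yloxy)phenol | C=CCOc1ccccc1O | intermediate
15 | 2-(hydroxymethyl)-6-(prop-2-en-1-yloxy)phenol (not isolated) | C=CCOc1cccc(CO)c1O | intermediate
16 | 2-hydroxy-3-(prop-2-en-1-yloxy)benzaldehyde | C=CCOc1cccc(C=O)c1O | intermediate
17 | 5-(chloromethyl)-2-hydroxy-3-(prop-2-en-1-yloxy)benzaldehyde | C=CCOc1cc(CCl)cc(C=O)c1O | intermediate
18 | 2-hydroxy-5-(hydroxymethyl)-3-(prop-2-en-1-yloxy)benzaldehyde | C=CCOc1cc(CO)cc(C=O)c1O | intermediate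
19 | 2-[(tert-butyldimethylsilyl)oxy]-5-{[(tert-butyldimethylsilyl)oxy]methyl}-3-(prop-2-en-1-yloxy)benzaldehyde | C=CCOc1cc(CO[Si](C)(C)C(C)(C)C)cc(C=O)c1O[Si](C)(C)C(C)(C)C | intermediate
20 | {2-[(tert-butyldimethylsilyl)oxy]-5-{[(tert-butyldimethylsilyl)oxy]methyl}-3-(prop-2-en-1-yloxy)phenyl}methanol | C=CCOc1cc(CO[Si](C)(C)C(C)(C)C)cc(CO)c1O[Si](C)(C)C(C)(C)C | intermediate
21 | {2-[(tert-butyldimethylsilyl)oxy]-5-{[(tert-butyldimethylsilyl)oxy]methyl}-3-(prop-2-en-1-yloxy)phenyl}methyl methanesulfonate (not isolated) | C=CCOc1cc(CO[Si](C)(C)C(C)(C)C)cc(COS(C)(=O)=O)c1O[Si](C)(C)C(C)(C)C | intermediate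
22 | tert-butyl{2-(chloromethyl)-4-{[(tert-butyldimethylsilyl)oxy]methyl}-6-(prop-2-en-1-yloxy)phenoxy}dimethylsilane | C=CCOc1cc(CO[Si](C)(C)C(C)(C)C)cc(CCl)c1O[Si](C)(C)C(C)(C)C | intermediate
23 | {2-[(tert-butyldimethylsilyl)oxy]-5-{[(tert-butyldimethylsilyl)oxy]methyl}-3-(prop-2-en-1-yloxy)benzyl}zinc chloride (not isolated) | C=CCOc1cc(CO[Si](C)(C)C(C)(C)C)cc(C[Zn]Cl)c1O[Si](C)(C)C(C)(C)C | intermediate
24 | tert-butyl{2-{[(4aR,8aS)-2,5,5,8a-tetramethyl-3,4,4a,5,6,7,8,8a-octahydronaphthalen-1-yl]methyl}-4-{[(tert-butyldimethylsilyl)oxy]methyl}-6-(prop-2-en-1-yloxy)phenoxy}dimethylsilane | CC1=C(Cc2cc(CO[Si](C)(C)C(C)(C)C)cc(OCC=C)c2O[Si](C)(C)C(C)(C)C)[C@@]2(C)CCCC(C)(C)[C@H]2CC1 | intermediate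
25 | 2-{[(4aR,8aS)-2,5,5,8a-tetramethyl-3,4,4a,5,6,7,8,8a-octahydronaphthalen-1-yl]methyl}-4-{[(tert-butyldimethylsilyl)oxy]methyl}-6-(prop-2-en-1-yloxy)phenol | CC1=C(Cc2cc(CO[Si](C)(C)C(C)(C)C)cc(OCC=C)c2O)[C@@]2(C)CCCC(C)(C)[C@H]2CC1 | intermediate
26 | 2-{[(4aR,8aS)-2,5,5,8a-tetramethyl-3,4,4a,5,6,7,8,8a-octahydronaphthalen-1-yl]methyl}-4-{[(tert-butyldimethylsilyl)oxy]methyl}-6-(prop-2-en-1-yloxy)phenyl hydrogen sulfate | CC1=C(Cc2cc(CO[Si](C)(C)C(C)(C)C)cc(OCC=C)c2OS(=O)(=O)O)[C@@]2(C)CCCC(C)(C)[C@H]2CC1 | intermediate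
27 | 2-{[(4aR,8aS)-2,5,5,8a-tetramethyl-3,4,4a,5,6,7,8,8a-octahydronaphthalen-1-yl]methyl}-4-{[(tert-butyldimethylsilyl)oxy]methyl}-6-hydroxyphenyl hydrogen sulfate (not isolated) | CC1=C(Cc2cc(CO[Si](C)(C)C(C)(C)C)cc(O)c2OS(=O)(=O)O)[C@@]2(C)CCCC(C)(C)[C@H]2CC1 | intermediate
28 | 2-{[(4aR,8aS)-2,5,5,8a-tetramethyl-3,4,4a,5,6,7,8,8a-octahydronaphthalen-1-yl]methyl}-6-hydroxy-4-(hydroxymethyl)phenyl hydrogen sulfate | CC1=C(Cc2cc(CO)cc(O)c2OS(=O)(=O)O)[C@@]2(C)CCCC(C)(C)[C@H]2CC1 | target

**Step count**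
Total: 17 steps. Longest linear sequence: 11 steps (catechol 13 to 28: steps 7–13, 14, 15–17). The decalin branch from 1 is 10 steps (1–6, 14–17).

**Three steps most likely to fail**

Step 3 (the proposed new nickel coupling) may give low conversion with the α-substituted enone or insufficient enantioselectivity. The fallback uses known chemistry; it sets out from alcohol 2 and enone 4 and comes back at decalone 8. Alcohol 2 is acylated with methyl chlorooxoacetate (Et3N, DMAP, CH2Cl2) to methyl 5-chloro-2-methylpentan-2-yl oxalate F1. One equivalent of CsOH in THF/H2O converts this into caesium 2-[(5-chloro-2-methylpentan-2-yl)oxy]-2-oxoacetate F2. A visible-light photoredox decarboxylative Giese addition of the derived tertiary radical to 4 (Ir[dF(CF3)ppy]2(dtbbpy)PF6 1 mol %, DME/DMF, H2O, blue LEDs) gives racemic 3-(5-chloro-2-methylpentan-2-yl)-2-methylcyclohexan-1-one F3. KOtBu as in step 4 closes it to racemic cis-5,5,8a-trimethyl-octahydronaphthalen-1(2H)-one F4. Preparative supercritical-fluid chromatography on a chiral stationary phase then delivers the (4aR,8aS) enantiomer 8.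

Step 14 may stall because both partners are hindered (a tetrasubstituted triflate next to a quaternary carbon, and an ortho-silyloxy benzylic zinc). The fallback reverses the polarity; it sets out from ketone 10 and aldehyde 19 and comes back at 24. Ketone 10 is condensed with 2,4,6-triisopropylbenzenesulfonohydrazide (cat. HCl, MeCN) to the trisylhydrazone F5. A Shapiro reaction (n-BuLi 2.2 equiv, THF/TMEDA, −78 → 0 °C) gives the C9 vinyllithium F6. This adds to aldehyde 19 at −78 °C to give the allylic/benzylic carbinol F7 as a mixture of epimers. Ionic hydrogenation (Et3SiH, CF3CO2H, CH2Cl2, −78 °C) removes the doubly activated hydroxyl with hydride delivery to the benzylic terminus, giving 24.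

Step 16 may be slow because the phenol is flanked on both sides, and the polar sulfate salt is awkward to purify. The fallback installs the sulfate as a neutral diester; it sets out from phenol 25 and comes back at 26. Phenol 25 reacts with 2,2,2-trichloroethyl chlorosulfate (Et3N, DMAP, THF) to give the aryl 2,2,2-trichloroethyl sulfate F8, which can be purified on silica. Zn dust and HCO2NH4 in MeOH then remove the trichloroethyl group reductively to give 26 as its ammonium salt.

**Further compounds**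
F1 | step 3 | methyl 5-chloro-2-methylpentan-2-yl oxalate | COC(=O)C(=O)OC(C)(C)CCCCl
F2 | step 3 | caesium 2-[(5-chloro-2-methylpentan-2-yl)oxy]-2-oxoacetate | [Cs+].[O-]C(=O)C(=O)OC(C)(C)CCCCl
F3 | step 3 | racemic 3-(5-chloro-2-methylpentan-2-yl)-2-methylcyclohexan-1-one | ClCCCC(C)(C)C1CCCC(=O)C1C
F4 | step 3 | racemic cis-5,5,8a-trimethyl-3,4,4a,5,6,7,8,8a-octahydronaphthalen-1(2H)-one (1:1 mixture of enantiomers) | O=C1[C@@]2(C)CCCC(C)(C)[C@H]2CCC1.O=C1[C@]2(C)CCCC(C)(C)[C@@H]2CCC1
F5 | step 14 | N'-[(4aR,8aS)-2,5,5,8a-tetramethyl-octahydronaphthalen-1(2H)-ylidene]-2,4,6-tri(propan-2-yl)benzenesulfonohydrazide | CC1C(=NNS(=O)(=O)c3c(C(C)C)cc(C(C)C)cc3C(C)C)[C@@]2(C)CCCC(C)(C)[C@H]2CC1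
F6 | step 14 | [(4aR,8aS)-2,5,5,8a-tetramethyl-3,4,4a,5,6,7,8,8a-octahydronaphthalen-1-yl]lithium | CC1=C([Li])[C@@]2(C)CCCC(C)(C)[C@H]2CC1
F7 | step 14 | {2-[(tert-butyldimethylsilyl)oxy]-5-{[(tert-butyldimethylsilyl)oxy]methyl}-3-(prop-2-en-1-yloxy)phenyl}[(4aR,8aS)-2,5,5,8a-tetramethyl-3,4,4a,5,6,7,8,8a-octahydronaphthalen-1-yl]methanol | CC1=C(C(O)c2cc(CO[Si](C)(C)C(C)(C)C)cc(OCC=C)c2O[Si](C)(C)C(C)(C)C)[C@@]2(C)CCCC(C)(C)[C@H]2CC1
F8 | step 16 | 2-{[(4aR,8aS)-2,5,5,8a-tetramethyl-3,4,4a,5,6,7,8,8a-octahydronaphthalen-1-yl]methyl}-4-{[(tert-butyldimethylsilyl)oxy]methyl}-6-(prop-2-en-1-yloxy)phenyl 2,2,2-trichloroethyl sulfate | CC1=C(Cc2cc(CO[Si](C)(C)C(C)(C)C)cc(OCC=C)c2OS(=O)(=O)OCC(Cl)(Cl)Cl)[C@@]2(C)CCCC(C)(C)[C@H]2CC1
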